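**Plan**

1. Numbering (elemanolide): C10 = quaternary carbon (methyl C14, vinyl C1=C2), C9 = ring CH2, C8 = acyloxy carbon, C7/C6 = lactone ring fusion (C11–C13 = methylene lactone), C5 = carbon carrying the hydroxy-isopropenyl group (C4, =C3H2, C15), C1'–C4' = side-chain acid.
2. Retrosynthesis: cut the C15–O bond (allylic oxidation) and the O8–C1' ester; then C11=C13, the lactone C6–O bond and C7–C11; last, in one operation, C8–C9 and C5–C10, which leaves isoprene and a four-membered ketone.
3. Enabling feature: O6 and O8 sit 1,3 across C7 and C5 is allylic, so C5–C6–C7–C8 is a latent 1,4-dipole (dienolate at C5, oxocarbenium at C8) that can be stored as the strained C5–C8 bond of a 3-alkoxy-2-isopropenylcyclobutanone; C9=C10 with its methyl and vinyl groups is isoprene itself.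
4. Forward: ketene–vinyl ether [2+2] gives the cyclobutanone; a Lewis acid formal (4+2) with isoprene closes the cyclohexanone ring with quaternary C10; then C7 alkylation, ketone reduction with lactone closure, α-methylenation, unmasking and acylation of O8 with the chiral-pool acid, C15 hydroxylation, ketal removal.
5. Stereochemistry: a 1-phenylethyl group on O8 (auxiliary and protecting group) sets C8 in the ring-forming step; C5 and C10 follow from the chair closure, C7 from alkylation anti to O8, C6 from thermodynamically controlled ketone reduction, C3' from (R)-malic acid.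

Key step: step 3

Remark: the enantiomer of 1-phenylethanol that furnishes the drawn C8 configuration is the one used, and methyl (R)-2-(2,2-dimethyl-1,3-dioxolan-4-yl)acetate is taken as a purchasable chiral-pool ester derived from (R)-malic acid.

**Route**

Step 1
Reactants: 1 1-phenylethanol; 2 vinyl acetate
Product: 3 [1-(ethenyloxy)ethyl]benzene
Conditions: [Ir(cod)Cl]2 (1 mol %), Na2CO3 (0.6 equiv), toluene, 100 °C
Reagents that add atoms: none
Why: Iridium-catalysed transfer vinylation of an alcohol with vinyl acetate should give the vinyl ether without breaking the C–O bond of the stereocentre, so its configuration is kept.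

Step 2
Reactants: 3 [1-(ethenyloxy)ethyl]benzene; 4 3-methylbut-2-enoyl chloride
Product: 6 3-(1-phenylethoxy)-2-(prop-1-en-2-yl)cyclobutan-1-one (mixture of ring diastereomers), via isopropenylketene 5 (not isolated)
Conditions: Et3N (3 equiv), 4 (2.5 equiv, slow addition), CH2Cl2, reflux
Reagents that add atoms: none
Why: 1,4-Dehydrochlorination of the acid chloride gives the vinylketene, which should add to the electron-rich vinyl ether in a thermal ketene–alkene [2+2] cycloaddition (carbonyl carbon to the ether β-carbon); both new ring stereocentres are erased in step 3, so their mixture does not matter.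

Step 3
Reactants: 6 3-(1-phenylethoxy)-2-(prop-1-en-2-yl)cyclobutan-1-one; 7 isoprene
Product: 10 (2S,3S,5S)-3-ethenyl-3-methyl-5-(1-phenylethoxy)-2-(prop-1-en-2-yl)cyclohexan-1-one, via oxocarbenium dienolate 8 (not isolated), via allyl cation dienolate 9 (not isolated)
Conditions: SnCl4 (20 mol %), 2,6-di-tert-butyl-4-methylpyridine (30 mol %), 7 (15 equiv), CH2Cl2, −78 to −40 °C
Reagents that add atoms: none
Why: Proposed new method: SnCl4 on the ketone oxygen lets the strained C5–C8 bond (allylic, α to the carbonyl and aligned with an ether lone pair) ionise to the tin (Z)-dienolate/oxocarbenium pair 8, isoprene adds through C9 (its CH2 next to the methyl-bearing carbon) to C8 to give the tertiary allyl cation 9, and the dienolate carbon C5 then bonds to C10, releasing SnCl4. The closest known reaction type is the Lewis acid-catalysed formal (4+2) cycloaddition of 3-alkoxycyclobutanones with allylsilanes, with silyl enol ethers and, intramolecularly, with substituted alkenes; new is an unactivated 1,3-diene as the intermolecular two-carbon partner, which is about as nucleophilic toward carbocations as an allylsilane and leaves a better stabilised cation. The one ring formed is the cyclohexanone, closed by C-alkylation of the enolate in a 6-(enolendo)-exo-trig mode through a chair. C8 is set by the 1-phenylethyl group (used as whichever enantiomer delivers 8S), whose C–H lies in the plane of the (E)-oxocarbenium ion (allylic strain) so that the diene adds to the face opposite phenyl; C5 and C10 follow from the chair in which the ether, the isopropenyl group (cis to the tin-bound oxygen in the (Z)-dienolate that least-motion ring opening gives) and the vinyl arm are equatorial and the methyl group axial, the arrangement in which C3 of the dienolate and C2 of the allyl cation overlap in phase as in the chair Cope transition state that links germacranes and elemanes. The step needs capture of 8 by the diene to outrun its collapse to a cyclohexenone by bonding of C3 to C8, which the (Z)-dienolate geometry forbids and the excess of 7 further disfavours; it needs cleavage of C5–C8 and not C7–C8, secured by the allylic, more substituted bond; and it needs closure at C10 and not at C2, secured by six- over eight-membered ring formation, with the hindered pyridine suppressing protic polymerisation of 7.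

Step 4
Reactants: 10 (2S,3S,5S)-3-ethenyl-3-methyl-5-(1-phenylethoxy)-2-(prop-1-en-2-yl)cyclohexan-1-one; 11 methyl bromoacetate
Product: 12 methyl 2-[(1R,3S,4S,6S)-4-ethenyl-4-methyl-2-oxo-6-(1-phenylethoxy)-3-(prop-1-en-2-yl)cyclohexyl]acetate
Conditions: LiN(iPr)2 (1.05 equiv), THF, −78 °C; then 11, DMPU, −78 to −45 °C
Reagents that add atoms: none
Why: Kinetic deprotonation by the hindered amide should take the C7 methylene and not the tertiary C5–H next to the quaternary carbon, and SN2 alkylation of the cold lithium enolate (too cold to expel the β-alkoxide) should occur anti to the adjacent C8 ether to give the trans, equatorial acetate arm, which is also the thermodynamic C7 epimer.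

Step 5
Reactants: 12 methyl 2-[(1R,3S,4S,6S)-4-ethenyl-4-methyl-2-oxo-6-(1-phenylethoxy)-3-(prop-1-en-2-yl)cyclohexyl]acetate
Product: 14 (3aR,4S,6S,7S,7aR)-6-ethenyl-6-methyl-4-(1-phenylethoxy)-7-(prop-1-en-2-yl)hexahydro-1-benzofuran-2(3H)-one, via hydroxy ester 13 (not isolated)
Conditions: SmI2 (2.5 equiv), THF/MeOH, −78 to 0 °C; then pyridinium p-toluenesulfonate (cat.), toluene, 60 °C
Reagents that add atoms: none
Why: Ketyl (single-electron) reduction by SmI2 is thermodynamically controlled like a dissolving-metal reduction and should place the C6 oxygen equatorial, trans to both neighbours, whereas hydride reagents would approach away from the axial C10 methyl and give the axial alcohol; the trans hydroxyl and ester arm then close to the trans-fused γ-lactone, and alkenes, ester and benzylic ether are inert to SmI2.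

Step 6
Reactants: 14 (3aR,4S,6S,7S,7aR)-6-ethenyl-6-methyl-4-(1-phenylethoxy)-7-(prop-1-en-2-yl)hexahydro-1-benzofuran-2(3H)-one
Product: 17 (3aR,4S,6S,7S,7aR)-6-ethenyl-6-methyl-3-methylidene-4-(1-phenylethoxy)-7-(prop-1-en-2-yl)hexahydro-1-benzofuran-2(3H)-one, via Mannich base 15 (not isolated), via ammonium iodide 16 (not isolated)
Conditions: LiN(iPr)2, THF, −78 °C; Me2N=CH2+ I−, −78 to 0 °C; then MeI, MeOH, 23 °C; then aq NaHCO3, CH2Cl2
Reagents that add atoms: N,N-dimethylmethyleneiminium iodide (Eschenmoser's salt), C=[N+](C)C.[I-]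
Why: Mannich reaction of the lactone enolate, N-methylation and E1cB loss of trimethylamine is the standard α-methylenation of γ-lactones; no existing stereocentre is touched and the transient C11 centre disappears on elimination.

Step 7
Reactants: 17 (3aR,4S,6S,7S,7aR)-6-ethenyl-6-methyl-3-methylidene-4-(1-phenylethoxy)-7-(prop-1-en-2-yl)hexahydro-1-benzofuran-2(3H)-one
Product: 18 (3aR,4S,6S,7S,7aR)-6-ethenyl-4-hydroxy-6-methyl-3-methylidene-7-(prop-1-en-2-yl)hexahydro-1-benzofuran-2(3H)-one
Conditions: BCl3 (2 equiv), pentamethylbenzene (3 equiv), CH2Cl2, −78 °C; then MeOH, aq NaHCO3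
Reagents that add atoms: none
Why: Lewis acid cleavage of the secondary benzylic ether, with pentamethylbenzene as a non-basic Friedel–Crafts trap for the 1-phenylethyl cation, should free the C8 hydroxyl with retention (the benzylic C–O bond breaks, not C8–O) and at −78 °C should leave the three alkenes and the lactone alone.

Step 8
Reactants: 19 methyl 2-[(4R)-2,2-dimethyl-1,3-dioxolan-4-yl]acetate
Product: 22 methyl 2-[(4R)-2,2-dimethyl-1,3-dioxolan-4-yl]prop-2-enoate, via Mannich base 20 (not isolated), via ammonium iodide 21 (not isolated)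
Conditions: LiN(iPr)2, THF, −78 °C; Me2N=CH2+ I−, −78 to 0 °C; then MeI, MeOH, 23 °C; then aq NaHCO3, CH2Cl2
Reagents that add atoms: N,N-dimethylmethyleneiminium iodide (Eschenmoser's salt), C=[N+](C)C.[I-]
Why: The same Mannich–methylation–elimination sequence on the ester enolate should give the α-methylene ester, since at −78 °C the enolate is trapped by the iminium salt before it can expel the β-alkoxide and trimethylamine is by far the better leaving group in the elimination; the stereocentre is the β-carbon and is not involved.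

Step 9
Reactants: 22 methyl 2-[(4R)-2,2-dimethyl-1,3-dioxolan-4-yl]prop-2-enoate
Product: 23 2-[(4R)-2,2-dimethyl-1,3-dioxolan-4-yl]prop-2-enoic acid
Conditions: LiOH, THF/H2O, 0 °C; then aq HCl to pH 4, 0 °C
Reagents that add atoms: lithium hydroxide, [Li+].[OH-]
Why: Saponification of the methyl ester by acyl substitution should give the acid, the ketal being stable to base and to brief cold acidification, and the stereocentre having no acidic hydrogen pathway to epimerise.

Step 10
Reactants: 18 (3aR,4S,6S,7S,7aR)-6-ethenyl-4-hydroxy-6-methyl-3-methylidene-7-(prop-1-en-2-yl)hexahydro-1-benzofuran-2(3H)-one; 23 2-[(4R)-2,2-dimethyl-1,3-dioxolan-4-yl]prop-2-enoic acid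
Product: 24 (3aR,4S,6S,7S,7aR)-6-ethenyl-6-methyl-3-methylidene-2-oxo-7-(prop-1-en-2-yl)octahydro-1-benzofuran-4-yl 2-[(4R)-2,2-dimethyl-1,3-dioxolan-4-yl]prop-2-enoate
Conditions: DCC, DMAP (cat.), CH2Cl2, 0 to 23 °C
Reagents that add atoms: none
Why: Steglich esterification acylates the only free hydroxyl, the equatorial C8–OH, through the acylpyridinium ion without touching a stereocentre.

Step 11
Reactants: 24 (3aR,4S,6S,7S,7aR)-6-ethenyl-6-methyl-3-methylidene-2-oxo-7-(prop-1-en-2-yl)octahydro-1-benzofuran-4-yl 2-[(4R)-2,2-dimethyl-1,3-dioxolan-4-yl]prop-2-enoate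
Product: 25 (3aR,4S,6S,7R,7aR)-6-ethenyl-7-(3-hydroxyprop-1-en-2-yl)-6-methyl-3-methylidene-2-oxooctahydro-1-benzofuran-4-yl 2-[(4R)-2,2-dimethyl-1,3-dioxolan-4-yl]prop-2-enoate
Conditions: SeO2 (0.3 equiv), tBuOOH (3 equiv), CH2Cl2, 0 to 23 °C
Reagents that add atoms: tert-butyl hydroperoxide, CC(C)(C)OO (terminal oxidant; its oxygen is passed on by the catalyst selenium dioxide, O=[Se]=O)
Why: The SeO2 ene reaction and [2,3]-sigmatropic shift (allylic oxidation) should hydroxylate the methyl group of the isopropenyl unit, the only electron-rich alkene with allylic hydrogen (CH3 before the hindered C5–H; the vinyl group has none and both acrylate-type alkenes are electron-poor); no stereocentre is formed.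

Step 12
Reactants: 25 (3aR,4S,6S,7R,7aR)-6-ethenyl-7-(3-hydroxyprop-1-en-2-yl)-6-methyl-3-methylidene-2-oxooctahydro-1-benzofuran-4-yl 2-[(4R)-2,2-dimethyl-1,3-dioxolan-4-yl]prop-2-enoate
Product: 26 (3aR,4S,6S,7R,7aR)-6-ethenyl-7-(3-hydroxyprop-1-en-2-yl)-6-methyl-3-methylidene-2-oxooctahydro-1-benzofuran-4-yl (3R)-3,4-dihydroxy-2-methylidenebutanoate (target)
Conditions: AcOH/THF/H2O (3:1:1), 40 °C
Reagents that add atoms: none
Why: Mild acid hydrolysis of the isopropylidene ketal should free the 1,2-diol while the esters, the lactone and the allylic alcohol survive, and no stereocentre is affected.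

**Compound list**

1 | 1-phenylethanol (one enantiomer; auxiliary stereochemistry not shown here or in the compounds that carry it) | CC(O)c1ccccc1 | starting material
2 | vinyl acetate | CC(=O)OC=C | starting material
3 | [1-(ethenyloxy)ethyl]benzene | C=COC(C)c1ccccc1 | intermediate
4 | 3-methylbut-2-enoyl chloride | CC(C)=CC(=O)Cl | starting material
5 | isopropenylketene (3-methylbuta-1,3-dien-1-one) | C=C(C)C=C=O | intermediate (not isolated)
6 | 3-(1-phenylethoxy)-2-(prop-1-en-2-yl)cyclobutan-1-one, ring stereocentres as a mixture | CC(=C)C1C(=O)CC1OC(C)c2ccccc2 | intermediate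
7 | isoprene (2-methylbuta-1,3-diene) | C=CC(C)=C | starting material
8 | oxocarbenium dienolate: ring-opened zwitterion of 6 with (Z)-dienolate and (E)-oxocarbenium ion, tin-bound in the flask, drawn without tin | C=C(C)/C=C(\[O-])C/C=[O+]/C(C)c1ccccc1 | intermediate (not isolated)
9 | allyl cation dienolate: adduct of 8 and isoprene with the C8–C9 bond in place (C8 S), tin-bound in the flask, drawn without tin | C=C(C)/C=C(\[O-])C[C@@H](OC(C)c1ccccc1)C[C+](C)C=C | intermediate (not isolated)
10 | (2S,3S,5S)-3-ethenyl-3-methyl-5-(1-phenylethoxy)-2-(prop-1-en-2-yl)cyclohexan-1-one | C=C[C@]1(C)C[C@H](OC(C)c2ccccc2)CC(=O)[C@H]1C(C)=C | intermediate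
11 | methyl bromoacetate | COC(=O)CBr | starting material
12 | methyl 2-[(1R,3S,4S,6S)-4-ethenyl-4-methyl-2-oxo-6-(1-phenylethoxy)-3-(prop-1-en-2-yl)cyclohexyl]acetate | C=C[C@]1(C)C[C@H](OC(C)c2ccccc2)[C@@H](CC(=O)OC)C(=O)[C@H]1C(C)=C | intermediate
13 | hydroxy ester: 12 with the ketone reduced to the equatorial (6α) alcohol, trans to both neighbours | C=C[C@]1(C)C[C@H](OC(C)c2ccccc2)[C@@H](CC(=O)OC)[C@H](O)[C@H]1C(C)=C | intermediate (not isolated)
14 | (3aR,4S,6S,7S,7aR)-6-ethenyl-6-methyl-4-(1-phenylethoxy)-7-(prop-1-en-2-yl)hexahydro-1-benzofuran-2(3H)-one (trans-fused lactone) | C=C[C@]1(C)C[C@H](OC(C)c3ccccc3)[C@H]2CC(=O)O[C@@H]2[C@H]1C(C)=C | intermediate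
15 | Mannich base: 14 with a dimethylaminomethyl group on the lactone α-carbon (either configuration there) | C=C[C@]1(C)C[C@H](OC(C)c3ccccc3)[C@H]2C(CN(C)C)C(=O)O[C@@H]2[C@H]1C(C)=C | intermediate (not isolated)
16 | ammonium iodide: N-methylated 15 | C=C[C@]1(C)C[C@H](OC(C)c3ccccc3)[C@H]2C(C[N+](C)(C)C)C(=O)O[C@@H]2[C@H]1C(C)=C.[I-] | intermediate (not isolated)
17 | (3aR,4S,6S,7S,7aR)-6-ethenyl-6-methyl-3-methylidene-4-(1-phenylethoxy)-7-(prop-1-en-2-yl)hexahydro-1-benzofuran-2(3H)-one | C=C[C@]1(C)C[C@H](OC(C)c3ccccc3)[C@H]2C(=C)C(=O)O[C@@H]2[C@H]1C(C)=C | intermediate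
18 | (3aR,4S,6S,7S,7aR)-6-ethenyl-4-hydroxy-6-methyl-3-methylidene-7-(prop-1-en-2-yl)hexahydro-1-benzofuran-2(3H)-one | C=C[C@]1(C)C[C@H](O)[C@H]2C(=C)C(=O)O[C@@H]2[C@H]1C(C)=C | intermediate
19 | methyl 2-[(4R)-2,2-dimethyl-1,3-dioxolan-4-yl]acetate | COC(=O)C[C@@H]1COC(C)(C)O1 | starting material
20 | Mannich base: 19 with a dimethylaminomethyl group on the ester α-carbon | COC(=O)C(CN(C)C)[C@@H]1COC(C)(C)O1 | intermediate (not isolated)
21 | ammonium iodide: N-methylated 20 | COC(=O)C(C[N+](C)(C)C)[C@@H]1COC(C)(C)O1.[I-] | intermediate (not isolated)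
22 | methyl 2-[(4R)-2,2-dimethyl-1,3-dioxolan-4-yl]prop-2-enoate | COC(=O)C(=C)[C@@H]1COC(C)(C)O1 | intermediate
23 | 2-[(4R)-2,2-dimethyl-1,3-dioxolan-4-yl]prop-2-enoic acid | OC(=O)C(=C)[C@@H]1COC(C)(C)O1 | intermediate
24 | (3aR,4S,6S,7S,7aR)-6-ethenyl-6-methyl-3-methylidene-2-oxo-7-(prop-1-en-2-yl)octahydro-1-benzofuran-4-yl 2-[(4R)-2,2-dimethyl-1,3-dioxolan-4-yl]prop-2-enoate | C=C[C@]1(C)C[C@H](OC(=O)C(=C)[C@@H]3COC(C)(C)O3)[C@H]2C(=C)C(=O)O[C@@H]2[C@H]1C(C)=C | intermediate
25 | (3aR,4S,6S,7R,7aR)-6-ethenyl-7-(3-hydroxyprop-1-en-2-yl)-6-methyl-3-methylidene-2-oxooctahydro-1-benzofuran-4-yl 2-[(4R)-2,2-dimethyl-1,3-dioxolan-4-yl]prop-2-enoate | C=C[C@]1(C)C[C@H](OC(=O)C(=C)[C@@H]3COC(C)(C)O3)[C@H]2C(=C)C(=O)O[C@@H]2[C@H]1C(=C)CO | intermediate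
26 | (3aR,4S,6S,7R,7aR)-6-ethenyl-7-(3-hydroxyprop-1-en-2-yl)-6-methyl-3-methylidene-2-oxooctahydro-1-benzofuran-4-yl (3R)-3,4-dihydroxy-2-methylidenebutanoate | C=C[C@]1(C)C[C@H](OC(=O)C(=C)[C@@H](O)CO)[C@H]2C(=C)C(=O)O[C@@H]2[C@H]1C(=C)CO | target

**Step count and risks**

Total step count: 12. Longest linear sequence: 10 steps (steps 1 to 7 and 10 to 12, from compound 1).

Steps most likely to fail:

Step 3 (Proposed new method). The ring-opened dipole may collapse by an internal 1,3-shift to a cyclohexenone before the diene arrives, the diene may polymerise cationically, the benzylic ether may ionise, or the chair closure may give poor selectivity at C10 and C5; the auxiliary may also induce C8 only partly, in which case the diastereomers are separated at 10. The fallback uses known chemistry and sets out from 6. The known formal (4+2) of 3-alkoxycyclobutanones with a silyl enol ether is run with 2-(trimethylsilyloxy)buta-1,3-diene (SnCl4, CH2Cl2, −78 °C) to give the 3-vinyl-3-silyloxy cyclohexanone F1, with C8 set by the same auxiliary, using the enantiomer that gives F1 as drawn. Acid (TsOH, CH2Cl2) eliminates silanol through the more acidic C5–H to give the cross-conjugated enone F2. Copper-catalysed 1,4-addition of MeMgBr (CuBr·SMe2 with an N-heterocyclic carbene ligand, conditions known to favour 1,4- over 1,6-addition on 3-alkenyl enones) then delivers methyl anti to the C8 ether, which leaves vinyl cis to it, and protonation of the enolate returns to the route at 10.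

Step 5. The ketone reduction may show poor facial selectivity and deliver the axial 6β-alcohol, which closes to the cis-fused lactone. The fallback sets out from 12 and makes that outcome deliberate: LiBH(sBu)3 (THF, −78 °C) attacks from the equatorial side and the 6β-alkoxide lactonises in the flask to the cis-fused lactone F3. LiOH opens it to the 6β-hydroxy acid F4, which is freed at 0 °C and used at once. Mitsunobu lactonisation (PPh3, DIAD, THF) then closes the ring with inversion at C6 and returns to the route at 14.

Step 4. Enolisation may go to the more acidic allylic C5–H instead of C7, or the C7 enolate may expel the C8 alkoxide.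

**Further compounds**

F1 | step 3 | (5S)-3-ethenyl-5-(1-phenylethoxy)-2-(prop-1-en-2-yl)-3-(trimethylsilyloxy)cyclohexan-1-one, mixture at C2 and C3 | C=CC1(O[Si](C)(C)C)C[C@H](OC(C)c2ccccc2)CC(=O)C1C(C)=C
F2 | step 3 | (5S)-3-ethenyl-5-(1-phenylethoxy)-2-(prop-1-en-2-yl)cyclohex-2-en-1-one | C=CC1=C(C(C)=C)C(=O)C[C@@H](OC(C)c2ccccc2)C1
F3 | step 5 | cis-fused lactone, the C6 epimer of 14 | C=C[C@]1(C)C[C@H](OC(C)c3ccccc3)[C@H]2CC(=O)O[C@H]2[C@H]1C(C)=C
F4 | step 5 | 6β-hydroxy acid obtained by opening F3 | C=C[C@]1(C)C[C@H](OC(C)c2ccccc2)[C@@H](CC(=O)O)[C@@H](O)[C@H]1C(C)=C
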